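The data were computed with made-up constants, and the scatter is random.

**Blind end.** I cannot read grey's end off runs that stop at 12.0 h when grey goes on to 100 h. So I follow one substrate molecule through the chances those runs show.

| flask | substrate | gas | remark | time |
|---|---|---|---|---|
| Saturday's | 0.046 M (fed, over 15 h) | 8.3 mM (held) | run made earlier; the fed solution adds 1.0 times the starting volume |  |
| Tuesday's | 0.20 M (fed, over 15 h) | 8.3 mM (held) | run made earlier; the fed solution adds 1.0 times the starting volume |  |
| teal | 0.26 M (fed, over 15 h) | 8.3 mM (held) | the fed solution adds 1.0 times the starting volume | 25 h |
| grey | 0.060 M | 8.3 mM | everything together at the start, the whole solution of substrate included, so that from the start the volume is larger by 1.0 times the starting volume | 100 h |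

- Saturday's (time / h: target / %, substrate / %): 1.00: 0.3, 6.9; 2.00: 0, 12.4; 4.00: 0.6, 25.3; 6.00: 0.5, 38.6; 12.0: 5.1, 72.5
- Tuesday's (time / h: target / %, substrate / %): 1.00: 0.3, 6.6; 3.00: 0, 20.0; 6.00: 2.0, 37.9; 8.00: 1.8, 50.1; 12.0: 5.2, 73.1

(scatter of a reading: 0.5 percentage points)

- every charge counts on the volume at the start, and the solution that is fed holds the whole dose
- the numbers in the tables scatter by 0.5 percentage points (one standard deviation)
- percentages count the whole charge, also what has not yet gone in

- which one finishes higher in amount of target, in percent of the substrate charged ("neither" within 2 percentage points) (teal / grey / neither)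
- amount of target at the end, in percent of the substrate charged, teal
- amount of target at the end, in percent of the substrate charged, grey

**Leaving chance.** Tuesday's charge is 4.35 times Saturday's, yet at 12.0 h substrate reads 73.1 % against 72.5 % of the 80.0 % fed. So, with gas held, a molecule's chance of leaving reads the same at these two charges. On average 7.20 % is missing after a charge-averaged stay of 4.80 h, which gives 0.0150 /h.

**The fork.** The fork share, a selectivity, is the target standing per substrate lost: 0.715.

**The chain.** Teal's charge has an average stay of 17.5 h, so I reckon 23.1 % lost and target at 16.5 %. Grey stays 100 h, so I reckon 77.7 % lost and target at 55.6 %.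

**Weak link.** That last product assumes target stays target. Saturday alone gives a share of 0.680 and Tuesday 0.754. Each share carries the scatter of 0.5 percentage points on a target reading near 5.1 %, so the spread measures nothing, but it leaves room for a return. Target at 12.0 h is on average 4.00 h old, so a return to substrate of 0.0257 /h could lie inside that spread. Its half-life, 26.9 h, is shorter than grey's time. Solving substrate and target together with that return gives grey 22.3 %. I commit to teal near 16.5 %, grey between 22.3 % and 55.6 %, and grey ahead.

**The forecast.** It gives 16.5 % for teal and 56 % for grey, and says “Grey wins simply because it has much more time”.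

**The flask.** The higher finish is grey, with teal at 15.8 % and grey at 31.8 %.

    substrate + partner ⇌ target (K = 92.0 /M, k = 1.50 /M/h)
    gas ⇌ partner, rate k2*(csat - [partner]) (kL = 54.0 /h)
    substrate + target → side product B (k = 0.0250 /M/h)
    substrate + 2 partner → side product A (k = 63.0 /M²/h)

**Share again.** The first step runs both ways. At its end teal's share is 0.681, while grey's at its end stands at 0.535, lower than the carried 0.715. For grey read at 25 h, the same reckoning gives 22.4 % target. That flask holds 20.8 % target and 70 % substrate, a share of 0.693.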